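**Retrosynthetic overview**

- Numbering: ring C1–C10 (Z C1=C10 with methyl C14 on C10, E C4=C5 with methyl C15 on C4), lactone C11(=C13H2)–C12(=O)–O–C6, hydroxyls on C7 and C9, ester on C8. The plan rests on C6: it is the allylic carbinol carbon next to C5 of the E alkene and it carries the lactone oxygen, while its neighbour C7 carries the C11–C12 acrylate unit.
- Last disconnection: the C8 ester, from the 9-O-silyl triol and (2S,3R)-2,3-dimethyloxirane-2-carboxylic acid (Sharpless epoxidation of (E)-2-methylbut-2-en-1-ol, then oxidation).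
- Key disconnection: C5–C6 and O–C12 in one operation. An E alkenyl iodide (C5), an aldehyde (C6) and a methyl acrylate unit on C7 give the ten-membered carbocycle by Nozaki–Hiyama–Kishi addition and the methylene lactone by attack of the C6 alkoxide on C12.
- Precursor: C7–C10 with the C8 and C9 centres from 2,3-O-isopropylidene-D-erythronolactone; Z C1=C10 by Wittig reaction of the C10 methyl ketone with a C1–C5 ylide (carboalumination of pent-4-yn-1-ol); C6 by hydroxymethylation of the C7 amide; C11–C13 by Felkin–Anh addition of a masked acrylate anion to the C7 ketone.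
- Ring order: dioxolane (from the start, removed in step 17), then carbocycle and lactone together (step 16), then the oxirane with the acid (step 21).

Key step: step 16

Assumption: (tributylstannyl)methanol and methyl 3-(dimethylamino)propanoate are bought as such.

**Route**

Step 1
Reactants: 1 2,3-O-isopropylidene-D-erythronolactone
Product: 2 [(4R,5R)-5-(hydroxymethyl)-2,2-dimethyl-1,3-dioxolan-4-yl](morpholin-4-yl)methanone
Conditions: morpholine, AlMe3, CH2Cl2, 0 °C to rt
Reagents that add atoms: morpholine C1COCCN1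
Why: Aminolysis of the γ-lactone by the dimethylaluminium amide of morpholine should open the acyl C–O bond without touching the two dioxolane centres (later C8 and C9), and the tertiary amide resists relactonisation and later serves as the acyl donor for C7.

Step 2
Reactants: 2 [(4R,5R)-5-(hydroxymethyl)-2,2-dimethyl-1,3-dioxolan-4-yl](morpholin-4-yl)methanone
Product: 3 (4S,5R)-2,2-dimethyl-5-(morpholine-4-carbonyl)-1,3-dioxolane-4-carbaldehyde
Conditions: Dess–Martin periodinane, pyridine, CH2Cl2, 0 °C to rt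
Reagents that add atoms: none
Why: Dess–Martin oxidation of the primary alcohol under buffered conditions should give the C10 aldehyde without epimerising the α-alkoxy centre C9 of the cis-dioxolane, and the crude aldehyde is used at once.

Step 3
Reactants: 3 (4S,5R)-2,2-dimethyl-5-(morpholine-4-carbonyl)-1,3-dioxolane-4-carbaldehyde
Product: 4 [(4R,5R)-5-(1-hydroxyethyl)-2,2-dimethyl-1,3-dioxolan-4-yl](morpholin-4-yl)methanone as a mixture of carbinol epimers
Conditions: MeMgBr, THF, −78 °C
Reagents that add atoms: methylmagnesium bromide C[Mg]Br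
Why: Grignard addition to the aldehyde at −78 °C is much faster than attack on the tertiary amide and brings in C14, and the new carbinol centre needs no control because step 4 removes it.

Step 4
Reactants: 4 [(4R,5R)-5-(1-hydroxyethyl)-2,2-dimethyl-1,3-dioxolan-4-yl](morpholin-4-yl)methanone as a mixture of carbinol epimers
Product: 5 1-[(4S,5R)-2,2-dimethyl-5-(morpholine-4-carbonyl)-1,3-dioxolan-4-yl]ethan-1-one
Conditions: Dess–Martin periodinane, pyridine, CH2Cl2, rt
Reagents that add atoms: none
Why: Dess–Martin oxidation of the secondary alcohol should converge both epimers on the C10 methyl ketone without a base strong enough to invert C9.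

Step 5
Reactants: 6 pent-4-yn-1-ol
Product: 8 (E)-5-iodo-4-methylpent-4-en-1-ol, via alkenylalane 7 (not isolated)
Conditions: AlMe3, Cp2ZrCl2 (cat.), CH2Cl2, 0 °C to rt; then I2, THF, −30 °C
Reagents that add atoms: trimethylaluminium C[Al](C)C; iodine I-I
Why: Zirconium-catalysed Negishi carboalumination adds methyl and aluminium syn across the terminal alkyne with methyl on the inner carbon, and iodinolysis of the carbon–aluminium bond with retention gives the E alkenyl iodide (C4=C5 with C15).

Step 6
Reactants: 8 (E)-5-iodo-4-methylpent-4-en-1-ol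
Product: 9 (E)-1,5-diiodo-2-methylpent-1-ene
Conditions: I2, PPh3, imidazole, CH2Cl2, 0 °C
Reagents that add atoms: iodine I-I
Why: Appel-type iodination converts the primary alcohol into the primary iodide by SN2 displacement of the oxyphosphonium group and leaves the alkenyl iodide alone.

Step 7
Reactants: 9 (E)-1,5-diiodo-2-methylpent-1-ene
Product: 10 [(E)-5-iodo-4-methylpent-4-en-1-yl]triphenylphosphonium iodide
Conditions: PPh3, MeCN, reflux
Reagents that add atoms: triphenylphosphine c1ccc(cc1)P(c1ccccc1)c1ccccc1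
Why: SN2 quaternisation of the phosphine takes place only at the sp3 carbon–iodine bond, so the Wittig salt for C1–C5 forms with the E alkenyl iodide intact.

Step 8
Reactants: 5 1-[(4S,5R)-2,2-dimethyl-5-(morpholine-4-carbonyl)-1,3-dioxolan-4-yl]ethan-1-one; 10 [(E)-5-iodo-4-methylpent-4-en-1-yl]triphenylphosphonium iodide
Product: 12 [(4R,5R)-5-[(2Z,6E)-7-iodo-6-methylhepta-2,6-dien-2-yl]-2,2-dimethyl-1,3-dioxolan-4-yl](morpholin-4-yl)methanone, via phosphorus ylide 11 (not isolated)
Conditions: 10, KN(SiMe3)2, THF, −78 °C; then 5, −78 °C to 0 °C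
Reagents that add atoms: none
Why: Wittig olefination of an α-alkoxy methyl ketone with a salt-free non-stabilised ylide is known to give the Z trisubstituted allylic ether (chain carbon C2 cis to the oxygenated carbon C9) through the kinetically favoured oxaphosphetane, the low temperature limits enolisation toward C9, and the amide and the alkenyl iodide do not react.

Step 9
Reactants: 13 (tributylstannyl)methanol
Product: 14 tributyl[(1-ethoxyethoxy)methyl]stannane
Conditions: ethyl vinyl ether, PPTS (cat.), CH2Cl2, rt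
Reagents that add atoms: ethyl vinyl ether C=COCC
Why: Acid-catalysed addition of the alcohol to the enol ether gives the mixed acetal, which protects the hydroxymethyl unit (C6) for tin–lithium exchange.

Step 10
Reactants: 12 [(4R,5R)-5-[(2Z,6E)-7-iodo-6-methylhepta-2,6-dien-2-yl]-2,2-dimethyl-1,3-dioxolan-4-yl](morpholin-4-yl)methanone; 14 tributyl[(1-ethoxyethoxy)methyl]stannane
Product: 18 2-hydroxy-1-[(4R,5R)-5-[(2Z,6E)-7-iodo-6-methylhepta-2,6-dien-2-yl]-2,2-dimethyl-1,3-dioxolan-4-yl]ethan-1-one, via alkoxymethyllithium 15 (not isolated), via alkoxymethylmagnesium bromide 16 (not isolated), via acetal-protected ketone 17 (not isolated)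
Conditions: 14, n-BuLi, THF, −78 °C; MgBr2·OEt2, −78 °C; then 12, −78 °C to 0 °C; aq. NH4Cl; then PPTS, MeOH, rt
Reagents that add atoms: none
Why: Tin–lithium exchange gives the α-alkoxymethyl carbanion, transmetalation to magnesium removes the risk of iodine–lithium exchange at the alkenyl iodide, acylation of this Grignard reagent by the morpholine amide stops at the chelated tetrahedral adduct and so gives the C7 ketone, and mild methanolysis cleaves the acyclic acetal but not the dioxolane.

Step 11
Reactants: 18 2-hydroxy-1-[(4R,5R)-5-[(2Z,6E)-7-iodo-6-methylhepta-2,6-dien-2-yl]-2,2-dimethyl-1,3-dioxolan-4-yl]ethan-1-one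
Product: 19 1-[(4R,5R)-5-[(2Z,6E)-7-iodo-6-methylhepta-2,6-dien-2-yl]-2,2-dimethyl-1,3-dioxolan-4-yl]-2-(triethylsilyloxy)ethan-1-one
Conditions: Et3SiCl, imidazole, CH2Cl2, 0 °C
Reagents that add atoms: chlorotriethylsilane CC[Si](Cl)(CC)CC
Why: Silylation of the primary α-hydroxy ketone is fast and gives a non-chelating C6 silyl ether, which supports Felkin–Anh control in step 12 and is the group that step 15 oxidises directly.

Step 12
Reactants: 19 1-[(4R,5R)-5-[(2Z,6E)-7-iodo-6-methylhepta-2,6-dien-2-yl]-2,2-dimethyl-1,3-dioxolan-4-yl]-2-(triethylsilyloxy)ethan-1-one; 20 methyl 3-(dimethylamino)propanoate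
Product: 22 methyl (3R)-2-[(dimethylamino)methyl]-3-hydroxy-3-[(4R,5R)-5-[(2Z,6E)-7-iodo-6-methylhepta-2,6-dien-2-yl]-2,2-dimethyl-1,3-dioxolan-4-yl]-4-(triethylsilyloxy)butanoate as a mixture of C2 epimers, via lithium enolate 21 (not isolated)
Conditions: 20, LiN(iPr)2, THF, −78 °C; then 19, −78 °C; aq. NH4Cl at −78 °C
Reagents that add atoms: none
Why: Aldol-type addition of the lithium enolate of the β-amino ester (a masked acrylate α-anion) to the activated α,α′-dioxygenated ketone should follow the polar Felkin–Anh model, with attack anti to the C8–O bond and C9 on the carbonyl-oxygen side, which places the new C7 hydroxyl syn to O8 in the C6–C9 zigzag (7R in target numbering), and the C11 centre is erased in step 14.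

Step 13
Reactants: 22 methyl (3R)-2-[(dimethylamino)methyl]-3-hydroxy-3-[(4R,5R)-5-[(2Z,6E)-7-iodo-6-methylhepta-2,6-dien-2-yl]-2,2-dimethyl-1,3-dioxolan-4-yl]-4-(triethylsilyloxy)butanoate as a mixture of C2 epimers
Product: 23 methyl (3R)-2-[(dimethylamino)methyl]-3-[(4R,5R)-5-[(2Z,6E)-7-iodo-6-methylhepta-2,6-dien-2-yl]-2,2-dimethyl-1,3-dioxolan-4-yl]-3,4-bis(triethylsilyloxy)butanoate as a mixture of C2 epimers
Conditions: Et3SiOTf, 2,6-lutidine, CH2Cl2, −78 °C to 0 °C
Reagents that add atoms: triethylsilyl trifluoromethanesulfonate CC[Si](CC)(CC)OS(=O)(=O)C(F)(F)F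
Why: The silyl triflate with 2,6-lutidine silylates the hindered tertiary C7 hydroxyl, which blocks retro-aldol cleavage in step 14 and gives the α-silyloxy group that directs the key step.

Step 14
Reactants: 23 methyl (3R)-2-[(dimethylamino)methyl]-3-[(4R,5R)-5-[(2Z,6E)-7-iodo-6-methylhepta-2,6-dien-2-yl]-2,2-dimethyl-1,3-dioxolan-4-yl]-3,4-bis(triethylsilyloxy)butanoate as a mixture of C2 epimers
Product: 25 methyl (3R)-3-[(4R,5R)-5-[(2Z,6E)-7-iodo-6-methylhepta-2,6-dien-2-yl]-2,2-dimethyl-1,3-dioxolan-4-yl]-2-methylidene-3,4-bis(triethylsilyloxy)butanoate, via ammonium iodide 24 (not isolated)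
Conditions: MeI, MeCN, rt; then DBU, CH2Cl2, rt
Reagents that add atoms: none
Why: Quaternisation of the dimethylamino group and base-induced E1cB (Hofmann-type) elimination of trimethylamine from the β-ammonio ester unmask the C11=C13 methylene ester, the ammonium group being a far better leaving group than the β-silyloxy group on C7.

Step 15
Reactants: 25 methyl (3R)-3-[(4R,5R)-5-[(2Z,6E)-7-iodo-6-methylhepta-2,6-dien-2-yl]-2,2-dimethyl-1,3-dioxolan-4-yl]-2-methylidene-3,4-bis(triethylsilyloxy)butanoate
Product: 26 methyl (3S)-3-[(4R,5R)-5-[(2Z,6E)-7-iodo-6-methylhepta-2,6-dien-2-yl]-2,2-dimethyl-1,3-dioxolan-4-yl]-2-methylidene-4-oxo-3-(triethylsilyloxy)butanoate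
Conditions: (COCl)2, DMSO, CH2Cl2, −78 °C to −40 °C; then Et3N, to 0 °C
Reagents that add atoms: none
Why: Under Swern conditions a primary triethylsilyl ether is cleaved by the chlorosulfonium salt and oxidised in the same flask while the tertiary silyl ether stays, so the C6 aldehyde forms without a free C6 hydroxyl that could lactonise onto the C12 ester, and the α-quaternary aldehyde cannot epimerise (the descriptor at C7 changes only through the priority order).

Step 16
Reactants: 26 methyl (3S)-3-[(4R,5R)-5-[(2Z,6E)-7-iodo-6-methylhepta-2,6-dien-2-yl]-2,2-dimethyl-1,3-dioxolan-4-yl]-2-methylidene-4-oxo-3-(triethylsilyloxy)butanoate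
Product: 29 (6R,7R,8R,9R)-8,9-(isopropylidenedioxy)-7-(triethylsilyloxy)germacra-1(10)Z,4E,11(13)-trien-12,6-olide, via alkenylchromium species 27 (not isolated), via chromium alkoxide 28 (not isolated)
Conditions: CrCl2 (excess), NiCl2 (cat.), degassed DMSO, rt, slow addition of 26 to a final 0.003 M
Reagents that add atoms: none
Why: Zerovalent nickel, formed from NiCl2 by CrCl2, inserts into the C5–iodine bond, the alkenyl group passes to trivalent chromium with retention of the E geometry, and the alkenylchromium 27 adds to the C6 aldehyde, the known course of Nozaki–Hiyama–Kishi macrocyclisations of alkenyl iodide aldehydes. This addition closes the ten-membered carbocycle by a 10-exo-trig attack of C5 on the carbonyl carbon, and the chromium alkoxide 28 then closes the lactone by a 5-exo-trig acyl substitution at the C12 methyl ester with loss of methoxide, as chromium alkoxides of 4-hydroxy-2-methylene esters are known to do. C6 is the only new stereocentre and is controlled by C7: the alkenyl carbon should approach anti to the C7–O(silyl) bond (polar Felkin–Anh) with the tethered C8 gauche on the carbonyl-oxygen side, which gives 6R and the trans-fused lactone. The step needs chemoselectivity for the aldehyde, which alkenylchromium reagents show in the presence of esters and acrylates, and it needs ring closure to beat dimerisation, which slow addition at high dilution and the folding imposed by the Z C1=C10 alkene and the cis-dioxolane should secure. The aldehyde has no α-hydrogen, so the C7 centre cannot be lost.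

Step 17
Reactants: 29 (6R,7R,8R,9R)-8,9-(isopropylidenedioxy)-7-(triethylsilyloxy)germacra-1(10)Z,4E,11(13)-trien-12,6-olide
Product: 30 7,8,9-trihydroxygermacra-1(10)Z,4E,11(13)-trien-12,6-olide with C6 to C9 arranged as in the target
Conditions: AcOH/H2O (4:1), 50 °C
Reagents that add atoms: none
Why: Acid-catalysed hydrolysis cleaves the tertiary silyl ether and the dioxolane (through the oxocarbenium ion at the ketal carbon), and a weak acid is chosen so that the two ring alkenes, each deactivated by an allylic oxygen, are not protonated.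

Step 18
Reactants: 30 7,8,9-trihydroxygermacra-1(10)Z,4E,11(13)-trien-12,6-olide with C6 to C9 arranged as in the target
Product: 31 7,8-dihydroxy-9-(triethylsilyloxy)germacra-1(10)Z,4E,11(13)-trien-12,6-olide with C6 to C9 arranged as in the target
Conditions: Et3SiCl, imidazole, DMF, −30 °C
Reagents that add atoms: chlorotriethylsilane CC[Si](Cl)(CC)CC
Why: Kinetic silylation should take the allylic C9 hydroxyl, flanked by the sp2 carbon C10, in preference to the C8 hydroxyl next to the fully substituted C7, and the tertiary C7 hydroxyl does not react with the chlorosilane at this temperature.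

Step 19
Reactants: 32 (E)-2-methylbut-2-en-1-ol
Product: 33 [(2R,3R)-2,3-dimethyloxiran-2-yl]methanol
Conditions: Ti(OiPr)4 (cat.), D-(−)-diethyl tartrate (cat.), t-BuOOH, 4 Å molecular sieves, CH2Cl2, −20 °C
Reagents that add atoms: tert-butyl hydroperoxide CC(C)(C)OO
Why: Sharpless asymmetric epoxidation of the E allylic alcohol with the D-(−)-tartrate ligand delivers oxygen to the face that gives the (2R,3R) epoxy alcohol, and the alkene geometry is retained so that the two methyl groups stay cis.

Step 20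
Reactants: 33 [(2R,3R)-2,3-dimethyloxiran-2-yl]methanol
Product: 34 (2S,3R)-2,3-dimethyloxirane-2-carboxylic acid
Conditions: RuCl3 (cat.), NaIO4, MeCN/EtOAc/H2O, rt
Reagents that add atoms: water O
Why: Ruthenium tetroxide formed in the flask from RuCl3 and NaIO4 oxidises the primary alcohol through the aldehyde hydrate to the acid without opening the epoxide, and the descriptor at C2 becomes S only because the priority order changes.

Step 21
Reactants: 31 7,8-dihydroxy-9-(triethylsilyloxy)germacra-1(10)Z,4E,11(13)-trien-12,6-olide with C6 to C9 arranged as in the target; 34 (2S,3R)-2,3-dimethyloxirane-2-carboxylic acid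
Product: 36 (6R,7R,8R,9R)-8-[(2S,3R)-2,3-dimethyloxirane-2-carbonyloxy]-7-hydroxy-9-(triethylsilyloxy)germacra-1(10)Z,4E,11(13)-trien-12,6-olide, via mixed anhydride 35 (not isolated)
Conditions: 34, 2,4,6-trichlorobenzoyl chloride, Et3N, THF, rt; then 31, DMAP, toluene, rt to 40 °C
Reagents that add atoms: none
Why: Yamaguchi esterification through the mixed anhydride and its acylpyridinium ion acylates the only reactive hydroxyl, the secondary one on C8 (C9 is silylated and the tertiary C7 hydroxyl is too hindered), and the acid has no α-hydrogen so its two centres cannot epimerise.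

Step 22
Reactants: 36 (6R,7R,8R,9R)-8-[(2S,3R)-2,3-dimethyloxirane-2-carbonyloxy]-7-hydroxy-9-(triethylsilyloxy)germacra-1(10)Z,4E,11(13)-trien-12,6-olide
Product: 37 (6R,7R,8R,9R)-8-[(2S,3R)-2,3-dimethyloxirane-2-carbonyloxy]-7,9-dihydroxygermacra-1(10)Z,4E,11(13)-trien-12,6-olide (CNP0420662.1)
Conditions: HF·pyridine, pyridine, THF, 0 °C
Reagents that add atoms: none
Why: Buffered fluoride cleaves the silicon–oxygen bond of the secondary silyl ether under conditions that spare the epoxide, the C8 ester and the α-methylene lactone, and should give the target.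

**Compound list**

1 | 2,3-O-isopropylidene-D-erythronolactone | O=C1OC[C@H]2OC(C)(C)O[C@H]21 | starting material
2 | [(4R,5R)-5-(hydroxymethyl)-2,2-dimethyl-1,3-dioxolan-4-yl](morpholin-4-yl)methanone | O=C(N1CCOCC1)[C@@H]1OC(C)(C)O[C@@H]1CO | intermediate
3 | (4S,5R)-2,2-dimethyl-5-(morpholine-4-carbonyl)-1,3-dioxolane-4-carbaldehyde | O=C(N1CCOCC1)[C@@H]1OC(C)(C)O[C@@H]1C=O | intermediate
4 | [(4R,5R)-5-(1-hydroxyethyl)-2,2-dimethyl-1,3-dioxolan-4-yl](morpholin-4-yl)methanone, both carbinol epimers | O=C(N1CCOCC1)[C@@H]1OC(C)(C)O[C@@H]1C(C)O | intermediate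
5 | 1-[(4S,5R)-2,2-dimethyl-5-(morpholine-4-carbonyl)-1,3-dioxolan-4-yl]ethan-1-one | O=C(N1CCOCC1)[C@@H]1OC(C)(C)O[C@@H]1C(C)=O | intermediate
6 | pent-4-yn-1-ol | C#CCCCO | starting material
7 | [(E)-5-(dimethylalumanyloxy)-2-methylpent-1-en-1-yl]dimethylalane, formed in the flask | C[Al](C)OCCC/C(C)=C/[Al](C)C | intermediate
8 | (E)-5-iodo-4-methylpent-4-en-1-ol | OCCC/C(C)=C/I | intermediate
9 | (E)-1,5-diiodo-2-methylpent-1-ene | ICCC/C(C)=C/I | intermediate
10 | [(E)-5-iodo-4-methylpent-4-en-1-yl]triphenylphosphonium iodide | [I-].I/C=C(\C)CCC[P+](c1ccccc1)(c1ccccc1)c1ccccc1 | intermediate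
11 | [(E)-5-iodo-4-methylpent-4-en-1-ylidene]triphenylphosphorane, formed in the flask | I/C=C(\C)CCC=P(c1ccccc1)(c1ccccc1)c1ccccc1 | intermediate
12 | [(4R,5R)-5-[(2Z,6E)-7-iodo-6-methylhepta-2,6-dien-2-yl]-2,2-dimethyl-1,3-dioxolan-4-yl](morpholin-4-yl)methanone | O=C(N1CCOCC1)[C@@H]1OC(C)(C)O[C@@H]1/C(C)=C\CC/C(C)=C/I | intermediate
13 | (tributylstannyl)methanol | CCCC[Sn](CCCC)(CCCC)CO | starting material
14 | tributyl[(1-ethoxyethoxy)methyl]stannane | CCCC[Sn](CCCC)(CCCC)COC(C)OCC | intermediate
15 | [(1-ethoxyethoxy)methyl]lithium, formed in the flask | [Li]COC(C)OCC | intermediate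
16 | bromo[(1-ethoxyethoxy)methyl]magnesium, formed in the flask | Br[Mg]COC(C)OCC | intermediate
17 | 2-(1-ethoxyethoxy)-1-[(4R,5R)-5-[(2Z,6E)-7-iodo-6-methylhepta-2,6-dien-2-yl]-2,2-dimethyl-1,3-dioxolan-4-yl]ethan-1-one, acetal epimers, not isolated | CCOC(C)OCC(=O)[C@@H]1OC(C)(C)O[C@@H]1/C(C)=C\CC/C(C)=C/I | intermediate
18 | 2-hydroxy-1-[(4R,5R)-5-[(2Z,6E)-7-iodo-6-methylhepta-2,6-dien-2-yl]-2,2-dimethyl-1,3-dioxolan-4-yl]ethan-1-one | OCC(=O)[C@@H]1OC(C)(C)O[C@@H]1/C(C)=C\CC/C(C)=C/I | intermediate
19 | 1-[(4R,5R)-5-[(2Z,6E)-7-iodo-6-methylhepta-2,6-dien-2-yl]-2,2-dimethyl-1,3-dioxolan-4-yl]-2-(triethylsilyloxy)ethan-1-one | CC[Si](CC)(CC)OCC(=O)[C@@H]1OC(C)(C)O[C@@H]1/C(C)=C\CC/C(C)=C/I | intermediate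
20 | methyl 3-(dimethylamino)propanoate | CN(C)CCC(=O)OC | starting material
21 | lithium enolate of methyl 3-(dimethylamino)propanoate, formed in the flask | CN(C)CC=C(O[Li])OC | intermediate
22 | methyl (3R)-2-[(dimethylamino)methyl]-3-hydroxy-3-[(4R,5R)-5-[(2Z,6E)-7-iodo-6-methylhepta-2,6-dien-2-yl]-2,2-dimethyl-1,3-dioxolan-4-yl]-4-(triethylsilyloxy)butanoate, C2 epimers | CC[Si](CC)(CC)OC[C@](O)(C(CN(C)C)C(=O)OC)[C@@H]1OC(C)(C)O[C@@H]1/C(C)=C\CC/C(C)=C/I | intermediate
23 | methyl (3R)-2-[(dimethylamino)methyl]-3-[(4R,5R)-5-[(2Z,6E)-7-iodo-6-methylhepta-2,6-dien-2-yl]-2,2-dimethyl-1,3-dioxolan-4-yl]-3,4-bis(triethylsilyloxy)butanoate, C2 epimers | CC[Si](CC)(CC)OC[C@](O[Si](CC)(CC)CC)(C(CN(C)C)C(=O)OC)[C@@H]1OC(C)(C)O[C@@H]1/C(C)=C\CC/C(C)=C/I | intermediate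
24 | trimethylammonium iodide of 23 (N-methylated), not isolated | CC[Si](CC)(CC)OC[C@](O[Si](CC)(CC)CC)(C(C[N+](C)(C)C)C(=O)OC)[C@@H]1OC(C)(C)O[C@@H]1/C(C)=C\CC/C(C)=C/I.[I-] | intermediate
25 | methyl (3R)-3-[(4R,5R)-5-[(2Z,6E)-7-iodo-6-methylhepta-2,6-dien-2-yl]-2,2-dimethyl-1,3-dioxolan-4-yl]-2-methylidene-3,4-bis(triethylsilyloxy)butanoate | CC[Si](CC)(CC)OC[C@](O[Si](CC)(CC)CC)(C(=C)C(=O)OC)[C@@H]1OC(C)(C)O[C@@H]1/C(C)=C\CC/C(C)=C/I | intermediate
26 | methyl (3S)-3-[(4R,5R)-5-[(2Z,6E)-7-iodo-6-methylhepta-2,6-dien-2-yl]-2,2-dimethyl-1,3-dioxolan-4-yl]-2-methylidene-4-oxo-3-(triethylsilyloxy)butanoate | O=C[C@](O[Si](CC)(CC)CC)(C(=C)C(=O)OC)[C@@H]1OC(C)(C)O[C@@H]1/C(C)=C\CC/C(C)=C/I | intermediate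
27 | alkenylchromium dichloride from 26 (trivalent chromium in place of iodine on C5), formed in the flask | O=C[C@](O[Si](CC)(CC)CC)(C(=C)C(=O)OC)[C@@H]1OC(C)(C)O[C@@H]1/C(C)=C\CC/C(C)=C/[Cr](Cl)Cl | intermediate
28 | ring-closed C6 alkoxide of chromium dichloride (ten-membered ring formed, C12 still the methyl ester), formed in the flask | Cl[Cr](Cl)O[C@@H]1/C=C(\C)CC/C=C(/C)[C@H]2OC(C)(C)O[C@H]2[C@@]1(O[Si](CC)(CC)CC)C(=C)C(=O)OC | intermediate
29 | (6R,7R,8R,9R)-8,9-(isopropylidenedioxy)-7-(triethylsilyloxy)germacra-1(10)Z,4E,11(13)-trien-12,6-olide | C=C1C(=O)O[C@@H]2/C=C(\C)CC/C=C(/C)[C@H]3OC(C)(C)O[C@H]3[C@@]12O[Si](CC)(CC)CC | intermediate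
30 | 7,8,9-trihydroxygermacra-1(10)Z,4E,11(13)-trien-12,6-olide, C6 to C9 as in 37 | C=C1C(=O)O[C@@H]2/C=C(\C)CC/C=C(/C)[C@@H](O)[C@@H](O)[C@@]12O | intermediate
31 | 7,8-dihydroxy-9-(triethylsilyloxy)germacra-1(10)Z,4E,11(13)-trien-12,6-olide, C6 to C9 as in 37 | C=C1C(=O)O[C@@H]2/C=C(\C)CC/C=C(/C)[C@@H](O[Si](CC)(CC)CC)[C@@H](O)[C@@]12O | intermediate
32 | (E)-2-methylbut-2-en-1-ol | C/C=C(\C)CO | starting material
33 | [(2R,3R)-2,3-dimethyloxiran-2-yl]methanol | OC[C@@]1(C)O[C@@H]1C | intermediate
34 | (2S,3R)-2,3-dimethyloxirane-2-carboxylic acid | OC(=O)[C@@]1(C)O[C@@H]1C | intermediate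
35 | (2S,3R)-2,3-dimethyloxirane-2-carboxylic 2,4,6-trichlorobenzoic anhydride, formed in the flask | O=C(OC(=O)[C@@]1(C)O[C@@H]1C)c1c(Cl)cc(Cl)cc1Cl | intermediate
36 | (6R,7R,8R,9R)-8-[(2S,3R)-2,3-dimethyloxirane-2-carbonyloxy]-7-hydroxy-9-(triethylsilyloxy)germacra-1(10)Z,4E,11(13)-trien-12,6-olide | C=C1C(=O)O[C@@H]2/C=C(\C)CC/C=C(/C)[C@@H](O[Si](CC)(CC)CC)[C@@H](OC(=O)[C@@]3(C)O[C@@H]3C)[C@@]12O | intermediate
37 | (6R,7R,8R,9R)-8-[(2S,3R)-2,3-dimethyloxirane-2-carbonyloxy]-7,9-dihydroxygermacra-1(10)Z,4E,11(13)-trien-12,6-olide | C=C1C(=O)O[C@@H]2/C=C(\C)CC/C=C(/C)[C@@H](O)[C@@H](OC(=O)[C@@]3(C)O[C@@H]3C)[C@@]12O | target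

**Step count**

Total step count: 22. Longest linear sequence: 16 steps (steps 1–4, 8, 10–18, 21 and 22, from 1 to 37).

**Steps most likely to fail**

Step 16. The alkenylchromium may attack the other face of the C6 aldehyde if the chain cannot adopt the Felkin–Anh arrangement in the ring-closing transition state, which would give the 6-epimeric, cis-fused lactone. The fallback sets out from 26 and comes back at 29. The ring closure is run as in step 16 and the 6-epimeric lactone F1 is carried on. LiOH in THF/H2O opens it to the 6S seco hydroxy acid F2. Mitsunobu lactonisation (PPh3, DIAD, THF, high dilution) then closes the lactone by SN2 attack of the carboxylate on the activated allylic C6 carbinol, with inversion, and gives 29. C6 is then set by a stereospecific substitution and no longer by the face of the addition.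

Step 12. Proton transfer from the enolisable ketone 19 to the basic ester enolate returns starting material and can invert C8 to the trans-dioxolane, and the facial selectivity at C7 may be insufficient. The fallback sets out from 19 and comes back at 25; it brings in C11–C13 without base by a Mukaiyama aldol addition. Methyl acrylate and benzeneselenol (from PhSeSePh and NaBH4) give methyl 3-(phenylselanyl)propanoate F3. LiN(iPr)2 with Me3SiCl present gives its trimethylsilyl ketene acetal F4. F4 adds to 19 under BF3·OEt2 in CH2Cl2 at −78 °C (open transition state, monodentate Lewis acid, Felkin–Anh sense) to give the β-hydroxy ester F5. Et3SiOTf and 2,6-lutidine give the silyl ether F6. H2O2 with pyridine oxidises the selenide, and syn-elimination of the selenoxide toward its only β-hydrogen (on C11) gives 25.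

Step 17. The acid may induce transannular cyclisation of the 1(10),4-diene, ionisation of the allylic C9–O and C6–O bonds, or a shift of the lactone to the freed C8 hydroxyl while the dioxolane is hydrolysed. The fallback sets out from 18 and comes back at 30; the dioxolane is removed before the ring exists and all oxygens are carried as triethylsilyl ethers. Aqueous CF3CO2H in THF hydrolyses 18 to the trihydroxy ketone F7, and Et3SiCl with imidazole gives the tris-silyl ether F8. The chemistry of steps 12 to 16 (enolate addition, silylation of the C7 hydroxyl, elimination, Swern oxidation of the primary silyl ether only, chromium-mediated ring closure) then gives in turn the adduct F9, the tetrakis-silyl ether F10, the acrylate F11, the aldehyde F12 and the tris-silyl lactone F13. HF·pyridine in THF at 0 °C removes the three silyl groups and gives 30 with no acid hydrolysis on the ring.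

**Further compounds**

F1 | step 16 | 6-epimer of 29 (6S, cis-fused lactone) | C=C1C(=O)O[C@H]2/C=C(\C)CC/C=C(/C)[C@H]3OC(C)(C)O[C@H]3[C@@]12O[Si](CC)(CC)CC
F2 | step 16 | 6S seco hydroxy acid (lactone of F1 opened, C12 as the free acid) | O[C@H]1/C=C(\C)CC/C=C(/C)[C@H]2OC(C)(C)O[C@H]2[C@@]1(O[Si](CC)(CC)CC)C(=C)C(=O)O
F3 | step 12 | methyl 3-(phenylselanyl)propanoate | COC(=O)CC[Se]c1ccccc1
F4 | step 12 | trimethylsilyl ketene acetal of F3 | COC(O[Si](C)(C)C)=CC[Se]c1ccccc1
F5 | step 12 | analogue of 22 with phenylselanyl in place of dimethylamino (C2 epimers) | CC[Si](CC)(CC)OC[C@](O)(C(C[Se]c2ccccc2)C(=O)OC)[C@@H]1OC(C)(C)O[C@@H]1/C(C)=C\CC/C(C)=C/I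
F6 | step 12 | analogue of 23 with phenylselanyl in place of dimethylamino (C2 epimers) | CC[Si](CC)(CC)OC[C@](O[Si](CC)(CC)CC)(C(C[Se]c2ccccc2)C(=O)OC)[C@@H]1OC(C)(C)O[C@@H]1/C(C)=C\CC/C(C)=C/I
F7 | step 17 | (3R,4R,5Z,9E)-1,3,4-trihydroxy-10-iodo-5,9-dimethyldeca-5,9-dien-2-one | OCC(=O)[C@H](O)[C@H](O)/C(C)=C\CC/C(C)=C/I
F8 | step 17 | 1,3,4-tris(triethylsilyl) ether of F7 | CC[Si](CC)(CC)OCC(=O)[C@H](O[Si](CC)(CC)CC)[C@H](O[Si](CC)(CC)CC)/C(C)=C\CC/C(C)=C/I
F9 | step 17 | analogue of 22 with silyl ethers on C8 and C9 in place of the dioxolane (C11 epimers) | CC[Si](CC)(CC)OC[C@](O)(C(CN(C)C)C(=O)OC)[C@H](O[Si](CC)(CC)CC)[C@H](O[Si](CC)(CC)CC)/C(C)=C\CC/C(C)=C/I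
F10 | step 17 | analogue of 23 with silyl ethers on C8 and C9 in place of the dioxolane (C11 epimers) | CC[Si](CC)(CC)OC[C@](O[Si](CC)(CC)CC)(C(CN(C)C)C(=O)OC)[C@H](O[Si](CC)(CC)CC)[C@H](O[Si](CC)(CC)CC)/C(C)=C\CC/C(C)=C/I
F11 | step 17 | analogue of 25 with silyl ethers on C8 and C9 in place of the dioxolane | CC[Si](CC)(CC)OC[C@](O[Si](CC)(CC)CC)(C(=C)C(=O)OC)[C@H](O[Si](CC)(CC)CC)[C@H](O[Si](CC)(CC)CC)/C(C)=C\CC/C(C)=C/I
F12 | step 17 | analogue of 26 with silyl ethers on C8 and C9 in place of the dioxolane | O=C[C@](O[Si](CC)(CC)CC)(C(=C)C(=O)OC)[C@H](O[Si](CC)(CC)CC)[C@H](O[Si](CC)(CC)CC)/C(C)=C\CC/C(C)=C/I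
F13 | step 17 | 7,8,9-tris(triethylsilyloxy)germacra-1(10)Z,4E,11(13)-trien-12,6-olide, C6 to C9 as in 37 | C=C1C(=O)O[C@@H]2/C=C(\C)CC/C=C(/C)[C@@H](O[Si](CC)(CC)CC)[C@@H](O[Si](CC)(CC)CC)[C@@]12O[Si](CC)(CC)CC
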